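Readings and results are calculated with made-up constants; scatter was added.

Dividing a reading by its time gives a slope, and the flasks below are reckoned from that easy step.

in all of them: substrate 10 mM

| run | partner | free catalyst | remark | time |
|---|---|---|---|---|
| birch | 5 equiv | 0.036 mol% | run made earlier |  |
| maple | 5 equiv | 0.63 mol% | run made earlier |  |
| Wednesday's | 5.00 equiv | 0.4 mol% |  | 20 min |
| Tuesday's | 5.00 equiv | 0.15 mol% |  | 20 min |
| Thursday's | 5.00 equiv | 0.2 mol% |  | 20 min |
| Friday's | 5.00 equiv | 0.03 mol% |  | 20 min |
| Saturday's | 5.00 equiv | 0.1 mol% |  | 20 min |

| birch: time / min | birch: target / % | maple: time / min | maple: target / % |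
|---|---|---|---|
| 1.50 | 1.5 | 1.50 | 23.3 |
| 3.00 | 2.6 | 3.00 | 44.7 |
| 5.00 | 3.7 | 5.00 | 72.3 |
| 6.00 | 5.5 | 6.00 | 85.9 |
| 8.00 | 6.6 | 8.00 | 100.0 |
| 10.0 | 8.1 | 10.0 | 99.7 |

(readings scatter by 0.5 percentage points)



1. the flasks by amount of target, in percent of the substrate charged, highest first, at 20 min (Wednesday's / Tuesday's / Thursday's / Friday's / Saturday's)
2. the same order at 1.0 min (Wednesday's / Tuesday's / Thursday's / Friday's / Saturday's)
3. the amount of target, in percent of the substrate charged of the flask you put first, at 20 min
4. the amount of target, in percent of the substrate charged of the flask you put last, at 20 min

In the maple run, target stands at 44.7 % after 3.00 min and at 85.9 % after 6.00 min. The second stretch therefore adds 41 percentage points against 44.7 % in the first, although by the reading 55.3 % of the substrate is left when it begins. The rate of the maple run is thus close to zero order in substrate, and the concentration to try next is that of the catalyst.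

Let f be the target read, divided by the time and by the loading of free catalyst. The maple run at 6.00 min gives 22.7 /min, and f, the target made per minute per catalyst charged, is the turnover frequency. The second way to f is the birch run, with a loading smaller by a factor of 17.5, whose last reading gives 22.5 /min. These two come from different flasks and different times, so their agreement is a real check on the proportion to catalyst.

The earliest reading of the maple run parts from f. Carried back to 1.50 min, f gives 21.5 %, but the reading is 23.3 %, a gap of 1.8 points against a scatter of 0.5 points. The early reading of the maple run thus stands above what f gives, so the average sinks slowly with time in that run, and the reckoning here for 20 min should lean high.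

That reckoning orders the flasks by loading at both times. Friday's comes to 13.6 %. By this reckoning Wednesday's, with substrate as limiting reagent, finishes in 11.0 min, sooner than the 20 min asked.

The forecast argues likewise, “so the rate is first order in free catalyst”. It gives Wednesday's > Thursday's > Tuesday's > Saturday's > Friday's at 20 min and Wednesday's > Thursday's > Tuesday's > Saturday's > Friday's at 1.0 min, with 100 % on top and 13.8 % at the bottom, the last a shade above the reckoning here.

The flasks give Wednesday's > Thursday's > Tuesday's > Saturday's > Friday's at 20 min and Wednesday's > Thursday's > Tuesday's > Saturday's > Friday's at 1.0 min, with 100 % and 13.0 %.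

    partner + free catalyst → catalyst intermediate A (k = 2700 /M/min)
    catalyst intermediate A → by-product + catalyst intermediate B (k = 150 /min)
    substrate + catalyst intermediate B → catalyst intermediate C (k = 2.10 × 10⁵ /M/min)
    catalyst intermediate C → free catalyst + target (k = 38.0 /min)
    2 partner → homo dimer (k = 0.690 /M/min)

Friday's holds 13.0 % against the reckoned 13.6 %, an average of 21.7 /min, lower than f. On Saturday's, f reckons 45.4 % and the flask holds 42.9 %. In Friday's at 5.80 min, partner goes to homo dimer at 25 times the rate at which it goes into catalyst intermediate A. By 20.0 min, Friday's keeps 87 % of its substrate but 41 % of its partner.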